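**Retrosynthetic overview**
1. Target 15 ⇐ crotyl dimer 13 by olefin cross-metathesis (E-but-2-enyl → prenyl).
2. 13 ⇐ aryl (R)-but-3-en-2-yl ether 12 by a dearomative aromatic Claisen ([3,3]) rearrangement that forms the C4–CH2 bond and sets the only stereocentre by 1,3-chirality transfer.
3. 12 ⇐ ring A ether 5 + ring B ketone 8 by Mannich / ortho-quinone methide methylene bridging.
4. 5 ⇐ ketone 3 + (S)-but-3-en-2-ol (Mitsunobu, inversion); 3 ⇐ 2-methylphloroglucinol + butanoyl chloride; 8 ⇐ phlorobutyrophenone.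
5. Rings: no ring is built; both six-membered rings are bought as phloroglucinols, joined in step 4, and ring A is dearomatised in step 5.

Assumption: 1, 2, 4, 6, 7, 9 and 14 are purchased; CIP descriptors of the dearomatised ring refer to the enol tautomer drawn (these compounds are rapidly equilibrating enols with one fixed quaternary stereocentre).

**Step 1**
Reactants: 1 2-methylbenzene-1,3,5-triol; 2 butanoyl chloride
Product: 3 1-(2,4,6-trihydroxy-3-methylphenyl)butan-1-one
Conditions: AlCl3 (4 equiv), PhNO2/CH2Cl2, 0 °C → rt; aq. HCl work-up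
Reagents that add atoms: butanoyl chloride 2, CCCC(=O)Cl
Why: Friedel–Crafts C-acylation of the very electron-rich triol, whose two free ring positions are equivalent and whose first acyl group deactivates the ring toward a second acylation; no stereocentre.

**Step 2**
Reactants: 3 1-(2,4,6-trihydroxy-3-methylphenyl)butan-1-one; 4 (2S)-but-3-en-2-ol
Product: 5 1-[4-[(2R)-but-3-en-2-yloxy]-2,6-dihydroxy-3-methylphenyl]butan-1-one
Conditions: PPh3 (1.2 equiv), DIAD (1.2 equiv), THF, −20 °C → rt
Reagents that add atoms: (2S)-but-3-en-2-ol 4, C[C@H](O)C=C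
Why: Mitsunobu etherification in which the 4-OH (para to the ketone, most acidic and the only hydroxyl that cannot chelate the carbonyl) is alkylated, and SN2 displacement of the oxyphosphonium inverts the bought (S)-carbinol to the (R)-aryl ether.

**Step 3**
Reactants: 6 1-(2,4,6-trihydroxyphenyl)butan-1-one; 7 dimethyl sulfate
Product: 8 1-(2,6-dihydroxy-4-methoxyphenyl)butan-1-one
Conditions: Me2SO4 (1.0 equiv), K2CO3 (1.0 equiv), acetone, rt
Reagents that add atoms: dimethyl sulfate 7, COS(=O)(=O)OC
Why: Williamson-type O-methylation with one equivalent of base and electrophile selects the most acidic, non-chelated 4-OH of the acylphloroglucinol; no stereocentre.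

**Step 4**
Reactants: 5 1-[4-[(2R)-but-3-en-2-yloxy]-2,6-dihydroxy-3-methylphenyl]butan-1-one; 9 N,N-dimethylmethylideneammonium iodide (Eschenmoser's salt); 8 1-(2,6-dihydroxy-4-methoxyphenyl)butan-1-one
Product: 12 1-[3-[[2-[(2R)-but-3-en-2-yloxy]-5-butanoyl-4,6-dihydroxy-3-methylphenyl]methyl]-2,6-dihydroxy-4-methoxyphenyl]butan-1-one, via Mannich base 10 (not isolated), via ortho-quinone methide 11 (not isolated)
Conditions: 9 (1.0 equiv), Et3N (1.1 equiv), MeCN, 0 °C → rt; then 8 (3 equiv), 80 °C, N2 sweep
Reagents that add atoms: N,N-dimethylmethylideneammonium iodide 9, C[N+](C)=C.[I-]; coupling partner 8, CCCC(=O)c1c(O)cc(OC)cc1O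
Why: Mannich aminomethylation at the only free ring carbon of 5, then thermal loss of dimethylamine to an ortho-quinone methide that is C-alkylated (Michael-type) by the excess symmetric phenol 8, at a temperature well below that of the Claisen rearrangement so the ether stereocentre is untouched.

**Step 5**
Reactants: 12 1-[3-[[2-[(2R)-but-3-en-2-yloxy]-5-butanoyl-4,6-dihydroxy-3-methylphenyl]methyl]-2,6-dihydroxy-4-methoxyphenyl]butan-1-one
Product: 13 (4R)-2-butanoyl-4-[(2E)-but-2-en-1-yl]-6-[(3-butanoyl-2,4-dihydroxy-6-methoxyphenyl)methyl]-3,5-dihydroxy-4-methylcyclohexa-2,5-dien-1-one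
Conditions: degassed o-xylene (0.02 M), 140 °C, sealed tube
Reagents that add atoms: none
Why: Dearomative aromatic Claisen ([3,3]-sigmatropic) rearrangement through a chair transition state with the butenyl methyl pseudo-equatorial, which delivers the CH2 terminus to one face of the methyl-bearing ortho carbon (expected to be preferred over the carbon carrying the bulky 2,6-disubstituted benzyl group, a preference that is not secured), so the (R) C–O centre becomes the (4R) quaternary carbon with an E-alkene, and the dienone is trapped at once as the stable enolised triketone.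

**Step 6**
Reactants: 13 (4R)-2-butanoyl-4-[(2E)-but-2-en-1-yl]-6-[(3-butanoyl-2,4-dihydroxy-6-methoxyphenyl)methyl]-3,5-dihydroxy-4-methylcyclohexa-2,5-dien-1-one; 14 2-methylbut-2-ene
Product: 15 elaphopilosin A, (4R)-2-butanoyl-6-[(3-butanoyl-2,4-dihydroxy-6-methoxyphenyl)methyl]-3,5-dihydroxy-4-methyl-4-(3-methylbut-2-en-1-yl)cyclohexa-2,5-dien-1-one
Conditions: 14 (large excess, co-solvent), second-generation Grubbs catalyst RuCl2(=CHPh)(PCy3)(H2IMes) (10 mol %), CH2Cl2, 40 °C, sealed tube
Reagents that add atoms: 2-methylbut-2-ene 14, CC=C(C)C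
Why: Olefin cross-metathesis with excess 2-methylbut-2-ene exchanges the ethylidene end of the crotyl group for isopropylidene, giving a trisubstituted prenyl alkene that does not react further; the quaternary stereocentre is not involved.

**Compound list**
1 | 2-methylbenzene-1,3,5-triol (2-methylphloroglucinol) | Cc1c(O)cc(O)cc1O | starting material
2 | butanoyl chloride | CCCC(=O)Cl | starting material
3 | 1-(2,4,6-trihydroxy-3-methylphenyl)butan-1-one | CCCC(=O)c1c(O)cc(O)c(C)c1O | intermediate
4 | (2S)-but-3-en-2-ol | C[C@H](O)C=C | starting material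
5 | 1-[4-[(2R)-but-3-en-2-yloxy]-2,6-dihydroxy-3-methylphenyl]butan-1-one | CCCC(=O)c1c(O)cc(O[C@H](C)C=C)c(C)c1O | intermediate
6 | 1-(2,4,6-trihydroxyphenyl)butan-1-one (phlorobutyrophenone) | CCCC(=O)c1c(O)cc(O)cc1O | starting material
7 | dimethyl sulfate | COS(=O)(=O)OC | starting material
8 | 1-(2,6-dihydroxy-4-methoxyphenyl)butan-1-one | CCCC(=O)c1c(O)cc(OC)cc1O | intermediate
9 | N,N-dimethylmethylideneammonium iodide (Eschenmoser's salt) | C[N+](C)=C.[I-] | starting material
10 | 1-[4-[(2R)-but-3-en-2-yloxy]-3-[(dimethylamino)methyl]-2,6-dihydroxy-5-methylphenyl]butan-1-one (Mannich base) | CCCC(=O)c1c(O)c(CN(C)C)c(O[C@H](C)C=C)c(C)c1O | intermediate (not isolated)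
11 | 2-butanoyl-5-[(2R)-but-3-en-2-yloxy]-3-hydroxy-4-methyl-6-methylidenecyclohexa-2,4-dien-1-one (ortho-quinone methide) | CCCC(=O)C1=C(O)C(C)=C(O[C@H](C)C=C)C(=C)C1=O | intermediate (not isolated)
12 | 1-[3-[[2-[(2R)-but-3-en-2-yloxy]-5-butanoyl-4,6-dihydroxy-3-methylphenyl]methyl]-2,6-dihydroxy-4-methoxyphenyl]butan-1-one | CCCC(=O)c1c(O)c(Cc2c(OC)cc(O)c(C(=O)CCC)c2O)c(O[C@H](C)C=C)c(C)c1O | intermediate
13 | (4R)-2-butanoyl-4-[(2E)-but-2-en-1-yl]-6-[(3-butanoyl-2,4-dihydroxy-6-methoxyphenyl)methyl]-3,5-dihydroxy-4-methylcyclohexa-2,5-dien-1-one | CCCC(=O)C1=C(O)[C@](C)(C/C=C/C)C(O)=C(Cc2c(OC)cc(O)c(C(=O)CCC)c2O)C1=O | intermediate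
14 | 2-methylbut-2-ene | CC=C(C)C | starting material
15 | elaphopilosin A, (4R)-2-butanoyl-6-[(3-butanoyl-2,4-dihydroxy-6-methoxyphenyl)methyl]-3,5-dihydroxy-4-methyl-4-(3-methylbut-2-en-1-yl)cyclohexa-2,5-dien-1-one | CCCC(=O)C1=C(O)[C@](C)(CC=C(C)C)C(O)=C(Cc2c(OC)cc(O)c(C(=O)CCC)c2O)C1=O | target

**Totals**
Total step count: 6. Longest linear sequence: 5 (steps 1, 2, 4, 5, 6).

**Three steps most likely to fail**

Step 5 (Claisen rearrangement of 12). Both ortho carbons of the ether are substituted, so migration to the benzyl-bearing carbon would give a regioisomer. The expected preference for the methyl-bearing carbon rests only on sterics and on the ring A 6-OH being engaged across the bridge. A minor Z-alkene or boat pathway would also erode the ee after step 6. Fallback: set out from 5 and rearrange at the monomer stage with a traceless block. Chlorinate 5 at its only free ring carbon (NCS, MeCN, 0 °C) to 1-[4-[(2R)-but-3-en-2-yloxy]-3-chloro-2,6-dihydroxy-5-methylphenyl]butan-1-one F1. Heat as in step 5; the chlorine-bearing ortho carbon is deactivated toward ipso attack, leaving the methyl-bearing carbon as the only alkyl-bearing site. This gives (4S)-2-butanoyl-4-[(2E)-but-2-en-1-yl]-6-chloro-3,5-dihydroxy-4-methylcyclohexa-2,5-dien-1-one F2, with the same spatial arrangement as 13 (only the descriptor changes because of chlorine). Remove the chlorine with zinc dust (Zn) in AcOH at rt to give (4R)-2-butanoyl-4-[(2E)-but-2-en-1-yl]-3,5-dihydroxy-4-methylcyclohexa-2,5-dien-1-one F3. Treat F3 with 9 and Et3N to form (4R)-2-butanoyl-4-[(2E)-but-2-en-1-yl]-6-[(dimethylamino)methyl]-3,5-dihydroxy-4-methylcyclohexa-2,5-dien-1-one F4, and heat it with excess 8 as in step 4. The route is rejoined at 13.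

Step 2 (Mitsunobu with a secondary allylic alcohol on a triphenol). The risks are SN2′ attack giving the linear crotyl ether, partial loss of ee through ion pairs, and alkylation of a second hydroxyl. Fallback: set out from 3 and replace the SN2 etherification by an enantiospecific, branched-selective rhodium-catalysed allylic etherification that proceeds with net retention. (2R)-But-3-en-2-ol is converted with methyl chloroformate and pyridine into (2R)-but-3-en-2-yl methyl carbonate F5. F5 is coupled with the mono-sodium phenoxide of 3 (1 equiv NaN(SiMe3)2) using RhCl(PPh3)3/P(OMe)3 in THF at 0 °C → rt, an achiral catalyst. The route is rejoined at 5.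

Step 6 (cross-metathesis on the free polyphenol). The acidic, chelating enol and phenol groups of 13 may deactivate the ruthenium carbene, and the internal crotyl alkene is a slow partner. Fallback: set out from 13 and mask the acidic hydroxyls first. Acetylation (Ac2O, pyridine, cat. DMAP, rt) gives the tetra-O-acetate of 13 F6, with both enol hydroxyls of ring A and both phenols of ring B acetylated. Cross-metathesis of F6 with 14 under the step 6 conditions gives the tetra-O-acetate of 15 F7. Methanolysis (K2CO3, MeOH, rt) removes the four acetates and rejoins the route at 15.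

**Further compounds**
F1 | step 5 | 1-[4-[(2R)-but-3-en-2-yloxy]-3-chloro-2,6-dihydroxy-5-methylphenyl]butan-1-one | CCCC(=O)c1c(O)c(Cl)c(O[C@H](C)C=C)c(C)c1O
F2 | step 5 | (4S)-2-butanoyl-4-[(2E)-but-2-en-1-yl]-6-chloro-3,5-dihydroxy-4-methylcyclohexa-2,5-dien-1-one | CCCC(=O)C1=C(O)[C@](C)(C/C=C/C)C(O)=C(Cl)C1=O
F3 | step 5 | (4R)-2-butanoyl-4-[(2E)-but-2-en-1-yl]-3,5-dihydroxy-4-methylcyclohexa-2,5-dien-1-one | CCCC(=O)C1=C(O)[C@](C)(C/C=C/C)C(O)=CC1=O
F4 | step 5 | (4R)-2-butanoyl-4-[(2E)-but-2-en-1-yl]-6-[(dimethylamino)methyl]-3,5-dihydroxy-4-methylcyclohexa-2,5-dien-1-one | CCCC(=O)C1=C(O)[C@](C)(C/C=C/C)C(O)=C(CN(C)C)C1=O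
F5 | step 2 | (2R)-but-3-en-2-yl methyl carbonate | COC(=O)O[C@H](C)C=C
F6 | step 6 | tetra-O-acetate of 13 (ring A enol diacetate, ring B phenol diacetate, 4R) | CCCC(=O)C1=C(OC(C)=O)[C@](C)(C/C=C/C)C(OC(C)=O)=C(Cc2c(OC)cc(OC(C)=O)c(C(=O)CCC)c2OC(C)=O)C1=O
F7 | step 6 | tetra-O-acetate of 15 (ring A enol diacetate, ring B phenol diacetate, 4R) | CCCC(=O)C1=C(OC(C)=O)[C@](C)(CC=C(C)C)C(OC(C)=O)=C(Cc2c(OC)cc(OC(C)=O)c(C(=O)CCC)c2OC(C)=O)C1=O
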